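The route rests on one cut through the terminal, 2,2-disubstituted oxirane: its CH2 carbon (C3) is removed, so that the C2–C3 bond to the quaternary, aryl-bearing carbon and the C3–O1 bond are both made when a one-carbon sulfur ylide adds to an aryl ketone. That single enantioselective methylene transfer closes the three-membered ring and sets the only stereocentre while the isobutyrate arm is already in place. The ketone it needs is an aryl isobutyryloxymethyl ketone whose phenol is masked as a bulky, non-chelating triisopropylsilyl ether, made from 4-methoxy-3-methylphenol by ortho-acetylation, silylation, α-bromination and carboxylate displacement; silicon is exchanged for the tigloyl ester last.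

Key step: step 5

Assumption: which binaphthol antipode gives the (R)-oxirane from this ketone cannot be fixed by analogy alone; the ligand enantiomer for step 5 is to be chosen by a calibration run against the racemate.

Remark on descriptors: with oxirane O > CH2OC(=O) > oxirane CH2 > aryl, the target centre is (R); the silyl ether epoxide and the free phenol keep this descriptor, whereas the sulfoxonium betaine is (S) for the same spatial arrangement because CH2S outranks CH2O.

Step 1
Reactants: 1 4-methoxy-3-methylphenol; 2 acetic acid
Product: 3 1-(2-hydroxy-5-methoxy-4-methylphenyl)ethan-1-one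
Conditions: 2 (solvent), BF3·OEt2, 90 °C; then H2O, NaOAc
Reagents that add atoms: none
Why: BF3 activates acetic acid and, through the aryl acetate and its O–BF2 chelate, should deliver the acetyl group to C6, the free position ortho to the hydroxyl and para to the methyl group, in a Fries-type Friedel–Crafts ortho-acylation, the other ortho position being crowded between OH and CH3 and the para position blocked by OCH3.

Step 2
Reactants: 3 1-(2-hydroxy-5-methoxy-4-methylphenyl)ethan-1-one
Product: 4 1-[5-methoxy-4-methyl-2-(triisopropylsilyloxy)phenyl]ethan-1-one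
Conditions: i-Pr3SiOTf, 2,6-lutidine, CH2Cl2, 0 °C → rt
Reagents that add atoms: triisopropylsilyl trifluoromethanesulfonate, CC(C)[Si](OS(=O)(=O)C(F)(F)F)(C(C)C)C(C)C
Why: O-Silylation with the silyl triflate and a hindered pyridine base overcomes the hydrogen bond of the ortho-hydroxy ketone and should give the aryl triisopropylsilyl ether, a mask that removes the acidic OH, cannot chelate a metal and is bulky enough to resist carboxylate attack and O-to-O silyl shifts later on.

Step 3
Reactants: 4 1-[5-methoxy-4-methyl-2-(triisopropylsilyloxy)phenyl]ethan-1-one
Product: 6 2-bromo-1-[5-methoxy-4-methyl-2-(triisopropylsilyloxy)phenyl]ethan-1-one, via trimethylsilyl enol ether 5 (not isolated)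
Conditions: Me3SiOTf, Et3N, CH2Cl2, 0 °C; then NBS, THF, −78 → 0 °C
Reagents that add atoms: N-bromosuccinimide, O=C1CCC(=O)N1Br; trimethylsilyl trifluoromethanesulfonate, C[Si](C)(C)OS(=O)(=O)C(F)(F)F (its silyl group stays only in 5)
Why: Soft enolisation gives the silyl enol ether, whose C=C should take up electrophilic bromine from NBS far faster than the dialkoxy arene or the product ketone (α-bromination of a ketone through its silyl enol ether), so that ring bromination and dibromination are avoided.

Step 4
Reactants: 6 2-bromo-1-[5-methoxy-4-methyl-2-(triisopropylsilyloxy)phenyl]ethan-1-one; 7 isobutyric acid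
Product: 8 2-[5-methoxy-4-methyl-2-(triisopropylsilyloxy)phenyl]-2-oxoethyl 2-methylpropanoate
Conditions: i-Pr2NEt, MeCN, rt
Reagents that add atoms: none
Why: The ammonium carboxylate should displace bromide from the activated phenacyl-type CH2 (SN2 O-alkylation of a carboxylate) in the absence of fluoride, hydroxide or carbonate, conditions under which the aryl silyl ether stays in place.

Step 5
Reactants: 8 2-[5-methoxy-4-methyl-2-(triisopropylsilyloxy)phenyl]-2-oxoethyl 2-methylpropanoate; 9 trimethylsulfoxonium chloride
Product: 12 {(2R)-2-[5-methoxy-4-methyl-2-(triisopropylsilyloxy)phenyl]oxiran-2-yl}methyl 2-methylpropanoate, via dimethylsulfoxonium methylide 10 (not isolated), via betaine alkoxide 11 (not isolated)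
Conditions: 9, NaH, THF, reflux, then filtration (salt-free 10, 1.2 equiv); 10 added slowly to 8, LaLi3(binaphthoxide)3 (5 mol %, as whichever antipode furnishes the (R)-oxirane), [2,4,6-(MeO)3C6H2]3P=O (5 mol %), 5 Å MS, THF, rt
Reagents that add atoms: none
Why: The ylide carbon adds to the ketone carbonyl held on the Lewis acidic lanthanum centre of the lanthanum–lithium binaphthoxide, with the phosphine oxide as a ligand that tightens the chiral pocket, and the alkoxide of 11 then displaces dimethyl sulfoxide from the neighbouring CH2 to close the oxirane (3-exo-tet), so the C–CH2 and CH2–O bonds arise in one operation. The closest known reaction is the catalytic asymmetric Corey–Chaykovsky epoxidation of aryl methyl ketones with this catalyst; here CH3 is replaced by CH2OCOiPr and the ring carries an ortho substituent. The one new stereocentre is set in the addition step by the binaphthoxide ligands, which should distinguish the twisted, ortho-silyloxylated aryl group from the smaller acyloxymethyl arm and so expose one carbonyl face; the ring closure does not touch that carbon. Chemoselectivity for the ketone over the ester is secured by the branched, unactivated isobutyrate, which a stabilised sulfoxonium ylide should not acylate at room temperature, while slow addition of the ylide keeps deprotonation of the CH2 between carbonyl and ester oxygen, and the acyl shift that would follow, in check. The triisopropylsilyl group cannot chelate lanthanum and is too hindered to move to the alkoxide of 11, a shift that would free a phenoxide. Because the ester is present before the ring forms, no free alkoxide ever sits next to the finished epoxide.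

Step 6
Reactants: 12 {(2R)-2-[5-methoxy-4-methyl-2-(triisopropylsilyloxy)phenyl]oxiran-2-yl}methyl 2-methylpropanoate; 13 tigloyl chloride
Product: 15 4-methoxy-5-methyl-2-{(2R)-2-[(2-methylpropanoyloxy)methyl]oxiran-2-yl}phenyl (2E)-2-methylbut-2-enoate, via free phenol 14 (not isolated)
Conditions: Bu4NF, tiglic acid (1:1), THF, 0 °C; then pyridine, DMAP (cat.), 13, 0 °C
Reagents that add atoms: (2E)-2-methylbut-2-enoic acid (tiglic acid), C/C=C(\C)C(=O)O (buffer whose carboxylate enters the same acyl pool as 13)
Why: Fluoride should cleave the aryl O–Si bond while the acid keeps the released oxygen protonated, and the phenol is esterified in the same flask by DMAP-catalysed acyl transfer (fluoride desilylation followed by O-acylation), the buffer being the acid of the acyl group itself so that any anhydride formed can only transfer tigloyl, and neither operation touches the quaternary stereocentre.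

Compound list
1 | 4-methoxy-3-methylphenol | Cc1cc(O)ccc1OC | starting material
2 | acetic acid | CC(=O)O | starting material
3 | 1-(2-hydroxy-5-methoxy-4-methylphenyl)ethan-1-one | CC(=O)c1cc(OC)c(C)cc1O | intermediate
4 | 1-[5-methoxy-4-methyl-2-(triisopropylsilyloxy)phenyl]ethan-1-one | CC(=O)c1cc(OC)c(C)cc1O[Si](C(C)C)(C(C)C)C(C)C | intermediate
5 | {1-[5-methoxy-4-methyl-2-(triisopropylsilyloxy)phenyl]ethenyloxy}trimethylsilane (trimethylsilyl enol ether) | C=C(O[Si](C)(C)C)c1cc(OC)c(C)cc1O[Si](C(C)C)(C(C)C)C(C)C | intermediate
6 | 2-bromo-1-[5-methoxy-4-methyl-2-(triisopropylsilyloxy)phenyl]ethan-1-one | O=C(CBr)c1cc(OC)c(C)cc1O[Si](C(C)C)(C(C)C)C(C)C | intermediate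
7 | isobutyric acid (2-methylpropanoic acid) | CC(C)C(=O)O | starting material
8 | 2-[5-methoxy-4-methyl-2-(triisopropylsilyloxy)phenyl]-2-oxoethyl 2-methylpropanoate | CC(C)C(=O)OCC(=O)c1cc(OC)c(C)cc1O[Si](C(C)C)(C(C)C)C(C)C | intermediate
9 | trimethylsulfoxonium chloride | C[S+](C)(C)=O.[Cl-] | starting material
10 | dimethylsulfoxonium methylide | C[S+](C)(=O)[CH2-] | intermediate
11 | [(2S)-2-[5-methoxy-4-methyl-2-(triisopropylsilyloxy)phenyl]-3-(2-methylpropanoyloxy)-2-oxidopropyl]dimethyloxosulfonium (betaine alkoxide, held on the catalyst) | CC(C)C(=O)OC[C@]([O-])(C[S+](C)(C)=O)c1cc(OC)c(C)cc1O[Si](C(C)C)(C(C)C)C(C)C | intermediate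
12 | {(2R)-2-[5-methoxy-4-methyl-2-(triisopropylsilyloxy)phenyl]oxiran-2-yl}methyl 2-methylpropanoate | CC(C)C(=O)OC[C@]1(CO1)c1cc(OC)c(C)cc1O[Si](C(C)C)(C(C)C)C(C)C | intermediate
13 | tigloyl chloride, (2E)-2-methylbut-2-enoyl chloride | C/C=C(\C)C(Cl)=O | starting material
14 | [(2R)-2-(2-hydroxy-5-methoxy-4-methylphenyl)oxiran-2-yl]methyl 2-methylpropanoate (free phenol) | CC(C)C(=O)OC[C@]1(CO1)c1cc(OC)c(C)cc1O | intermediate
15 | 4-methoxy-5-methyl-2-{(2R)-2-[(2-methylpropanoyloxy)methyl]oxiran-2-yl}phenyl (2E)-2-methylbut-2-enoate | C/C=C(\C)C(=O)Oc1cc(C)c(OC)cc1[C@]1(COC(=O)C(C)C)CO1 | target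

Total step count: 6
Longest linear sequence: 6 steps (1 to 15)

Steps most likely to fail

Step 5. The catalyst may discriminate the two carbonyl faces poorly, because the acyloxymethyl arm is larger than the methyl group for which the pocket is proven. The addition may also be slow at the hindered carbonyl, leaving time for deprotonation of the activated CH2 and a subsequent acyl shift. The fallback sets out from 8 and comes back at 12, and moves the asymmetric step to a reagent-controlled epoxidation of an allylic alcohol:
- Ketone 8 is methylenated under non-basic conditions (Zn, CH2Br2, TiCl4, THF, 0 °C to rt; Lombardo–Takai methylenation) to 2-[5-methoxy-4-methyl-2-(triisopropylsilyloxy)phenyl]prop-2-en-1-yl 2-methylpropanoate F1.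
- The ester is cleaved reductively with i-Bu2AlH (CH2Cl2, −78 °C) to 2-[5-methoxy-4-methyl-2-(triisopropylsilyloxy)phenyl]prop-2-en-1-ol F2.
- Sharpless asymmetric epoxidation (Ti(O-i-Pr)4, L-(+)-diethyl tartrate, t-BuOOH, 4 Å MS, CH2Cl2, −20 °C) should give {(2S)-2-[5-methoxy-4-methyl-2-(triisopropylsilyloxy)phenyl]oxiran-2-yl}methanol F3. The (S) descriptor of the alcohol is the spatial arrangement of (R)-12, and L-(+)-tartrate is the antipode expected to give (S)-2-substituted glycidols.
- Acylation with isobutyric anhydride (Et3N, DMAP, CH2Cl2, 0 °C) returns 12.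

Step 6. During its lifetime the free phenolic oxygen may assist ionisation of the neighbouring benzylic oxirane C–O bond (quinone-methide-type opening), which would erode the stereocentre or destroy the ring. Pyridinium chloride may also open the epoxide. The fallback sets out from 12 (with 13) and comes back at 15, and exchanges silicon for the acyl group directly:
- 13 is converted with KF and 18-crown-6 in MeCN into (2E)-2-methylbut-2-enoyl fluoride F4.
- 12 is treated with F4 and a catalytic amount of Bu4N[Ph3SiF2] in THF at −20 °C.
- Each phenoxide released by fluoride is acylated at once and the acyl transfer returns fluoride, so no free phenol builds up on the way to 15.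

Step 4. The nucleophilic carboxylate or the bromide salt may strip the silyl group from the aryl oxygen, after which the phenoxide would close onto the bromomethyl ketone to a benzofuranone. The fallback sets out from 4 (through its enol ether 5) and comes back at 8, and introduces the oxygen by oxidation instead of substitution:
- Rubottom oxidation of 5 (m-CPBA, NaHCO3, CH2Cl2, 0 °C; then citric acid, MeOH) should give 2-hydroxy-1-[5-methoxy-4-methyl-2-(triisopropylsilyloxy)phenyl]ethan-1-one F5.
- Acylation with isobutyryl chloride (pyridine, DMAP cat., CH2Cl2, 0 °C) gives 8 without any halide displacement.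

Further compounds
F1 | step 5 | 2-[5-methoxy-4-methyl-2-(triisopropylsilyloxy)phenyl]prop-2-en-1-yl 2-methylpropanoate | C=C(COC(=O)C(C)C)c1cc(OC)c(C)cc1O[Si](C(C)C)(C(C)C)C(C)C
F2 | step 5 | 2-[5-methoxy-4-methyl-2-(triisopropylsilyloxy)phenyl]prop-2-en-1-ol | C=C(CO)c1cc(OC)c(C)cc1O[Si](C(C)C)(C(C)C)C(C)C
F3 | step 5 | {(2S)-2-[5-methoxy-4-methyl-2-(triisopropylsilyloxy)phenyl]oxiran-2-yl}methanol | OC[C@]1(CO1)c1cc(OC)c(C)cc1O[Si](C(C)C)(C(C)C)C(C)C
F4 | step 6 | (2E)-2-methylbut-2-enoyl fluoride | C/C=C(\C)C(F)=O
F5 | step 4 | 2-hydroxy-1-[5-methoxy-4-methyl-2-(triisopropylsilyloxy)phenyl]ethan-1-one | O=C(CO)c1cc(OC)c(C)cc1O[Si](C(C)C)(C(C)C)C(C)C
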